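**Plan**

1. Locants: ring C1 (methyl-bearing oxirane carbon), C2 (oxirane CH), C3 (CH2), C4 (carries the side chain), C5 and C6 (the two angeloyloxy carbons, C6 next to C1); side chain C7(=C14H2)–C8(OAc)–C9–C10=C11.
2. Retrosynthesis: cut C10=C11 (cross-metathesis), the C5 ester, the C1–C2 oxirane (C5–OH-directed epoxidation), the C6 ester (anti opening of a C5–C6 vinyl oxirane by angelic acid), C8–C9 (allylboration), then the ring bond C5–C6 together with that oxirane (intramolecular sulfonium-ylide epoxidation of an open-chain Z enal).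
3. Forward: the ring of (R)-carvone is opened between C5 and C6 (α′-hydroxylation, Pb(OAc)4), keeping C4 and the Z C1=C2 bond; C5 becomes CH2–S+Ph2 and C6 a Z enal; the six-membered ring is then re-closed between C5 and C6 as a cyclohexene-fused oxirane; the side chain is grown on a chloromethyl handle; the C1–C2 oxirane and the prenyl alkene come last.
4. Enabling feature: the bond to be made carries an oxygen at each end (C5–O, C6–O), so it is the C–C bond of a masked oxirane; C6 is attached to the ring C1(Me)=C2 double bond, whose Z geometry (carvone's enone) holds C6 and C3 cis, so the ylide carbon C5 and the aldehyde carbon C6 meet in a six-membered array next to stereocentre C4.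
5. Stereochemistry: C4 from (R)-carvone; C5/C6 from the key step (Ph2S+ trans to the C4 chain, oxygen enters C5 with inversion, hence cis to the chain); C6–O inverted by SN2 opening; C1/C2 by hydroxyl-directed epoxidation; C8 by reagent-controlled allylboration.

Key step: step 7

Remark: step 2 is assumed to give mainly the trans ketol drawn; the cis epimer would serve equally, because this carbon becomes CH2OH in step 3.

**Route**

Step 1
Reactants: 1 (R)-(−)-carvone
Product: 2 (5R)-5-(3-chloroprop-1-en-2-yl)-2-methylcyclohex-2-en-1-one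
Conditions: Ca(OCl)2, CO2 (s), CH2Cl2/H2O, 0 °C
Reagents that add atoms: calcium hypochlorite, [Ca+2].[O-]Cl.[O-]Cl
Why: Ene-type allylic chlorination by HOCl attacks only the electron-rich isopropenyl alkene and not the enone, giving a 2-(chloromethyl)allyl group that serves as a latent C8 aldehyde, with C4 untouched.

Step 2
Reactants: 2 (5R)-5-(3-chloroprop-1-en-2-yl)-2-methylcyclohex-2-en-1-one
Product: 4 (5S,6S)-5-(3-chloroprop-1-en-2-yl)-6-hydroxy-2-methylcyclohex-2-en-1-one, via potassium enolate 3 (not isolated)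
Conditions: KN(SiMe3)2, THF, −78 °C; then 2-(benzenesulfonyl)-3-phenyloxaziridine; AcOH, −78 °C
Reagents that add atoms: 2-(benzenesulfonyl)-3-phenyloxaziridine, O=S(=O)(N1OC1c1ccccc1)c1ccccc1
Why: Kinetic α′-deprotonation at C5 and Davis oxidation of the potassium enolate install the oxygen needed for C5–C6 cleavage, attack being expected anti to the C4 substituent, and the cold acidic quench keeps the alkoxide from displacing the allylic chloride.

Step 3
Reactants: 4 (5S,6S)-5-(3-chloroprop-1-en-2-yl)-6-hydroxy-2-methylcyclohex-2-en-1-one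
Product: 6 methyl (2Z,5S)-6-(chloromethyl)-5-(hydroxymethyl)-2-methylhepta-2,6-dienoate, via aldehyde ester 5 (not isolated)
Conditions: Pb(OAc)4, MeOH/PhH, 0 °C; then NaBH4, −20 °C
Reagents that add atoms: methanol, CO
Why: Glycol-type cleavage of the α-ketol by Pb(OAc)4 in methanol (through the methyl hemiketal) opens the ring between C5 and C6 to a C6 methyl ester and a C5 aldehyde, which NaBH4 reduces in the same flask before C4 can epimerise, so the ring-derived Z geometry and the C4 configuration are kept.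

Step 4
Reactants: 6 methyl (2Z,5S)-6-(chloromethyl)-5-(hydroxymethyl)-2-methylhepta-2,6-dienoate
Product: 7 (2Z,5S)-6-(chloromethyl)-5-(hydroxymethyl)-2-methylhepta-2,6-dien-1-ol
Conditions: i-Bu2AlH, CH2Cl2, −78 °C
Reagents that add atoms: none
Why: 1,2-Reduction of the enoate by i-Bu2AlH gives the Z allylic alcohol without touching the alkene geometry or, at this temperature, the allylic chloride.

Step 5
Reactants: 7 (2Z,5S)-6-(chloromethyl)-5-(hydroxymethyl)-2-methylhepta-2,6-dien-1-ol
Product: 8 (2Z,5S)-6-(chloromethyl)-5-(hydroxymethyl)-2-methylhepta-2,6-dienal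
Conditions: MnO2, CH2Cl2, 23 °C
Reagents that add atoms: none
Why: MnO2 oxidises only the allylic primary alcohol, giving the Z enal and leaving the saturated C5 alcohol free for activation.

Step 6
Reactants: 8 (2Z,5S)-6-(chloromethyl)-5-(hydroxymethyl)-2-methylhepta-2,6-dienal
Product: 10 [(2S,4Z)-2-(3-chloroprop-1-en-2-yl)-5-methyl-6-oxohex-4-en-1-yl]diphenylsulfonium trifluoromethanesulfonate, via primary triflate 9 (not isolated)
Conditions: Tf2O, 2,6-di-tert-butyl-4-methylpyridine, CH2Cl2, −78 °C; then Ph2S, −78 → 23 °C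
Reagents that add atoms: trifluoromethanesulfonic anhydride, O=S(=O)(OS(=O)(=O)C(F)(F)F)C(F)(F)F; diphenyl sulfide, c1ccc(Sc2ccccc2)cc1
Why: O-Triflation followed by SN2 alkylation of diphenyl sulfide gives an alkyldiphenylsulfonium salt whose only α-protons sit on C5, while the hindered pyridine takes up TfOH and spares the Z enal and the allylic chloride.

Step 7
Reactants: 10 [(2S,4Z)-2-(3-chloroprop-1-en-2-yl)-5-methyl-6-oxohex-4-en-1-yl]diphenylsulfonium trifluoromethanesulfonate
Product: 13 (1S,5S,6R)-5-(3-chloroprop-1-en-2-yl)-2-methyl-7-oxabicyclo[4.1.0]hept-2-ene, via sulfonium ylide 11 (not isolated), via oxido sulfonium betaine 12 (not isolated)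
Conditions: LiN(SiMe3)2, THF, −78 → 0 °C
Reagents that add atoms: none
Why: LiN(SiMe3)2 removes a proton from the S+–CH2 group (C5; the phenyl groups offer no other α-proton) to give the non-stabilised ylide 11, whose carbanion adds 1,2 to the Z-enal carbonyl (C6) to form betaine 12, and the alkoxide then displaces Ph2S at C5. The closest known reaction type is the Johnson–Corey–Chaykovsky epoxidation of aldehydes and enals by diphenylsulfonium alkylides, in its intramolecular epoxy-annulation form. The cyclohexene closes by 6-exo-trig attack on the C=O group, possible because the Z C1=C2 bond holds C6 and C3 cis, and the oxirane closes by 3-exo-tet displacement. C5 is controlled by C4: in the half-chair addition transition state the bulky Ph2S+ group should lie equatorial and trans to the equatorial C4 substituent, and SN2 closure inverts C5, so the oxygen ends cis to the C4 chain; C6 follows from C5, since only the betaine with O− and S+ trans on the ring can reach the anti-periplanar geometry needed for the necessarily cis-fused oxirane. The step needs α-deprotonation to beat E2 loss of Ph2S and γ-deprotonation of the enal, which the high kinetic acidity of the sulfonium α-protons, the hindered base and −78 °C should secure, and 1,2-addition is enforced because 1,4-addition would need a four-membered ring.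

Step 8
Reactants: 13 (1S,5S,6R)-5-(3-chloroprop-1-en-2-yl)-2-methyl-7-oxabicyclo[4.1.0]hept-2-ene
Product: 14 2-[(1S,5S,6R)-2-methyl-7-oxabicyclo[4.1.0]hept-2-en-5-yl]prop-2-enal
Conditions: N-methylmorpholine N-oxide, NaI (cat.), NaHCO3, MeCN, 45 °C
Reagents that add atoms: N-methylmorpholine N-oxide, C[N+]1([O-])CCOCC1
Why: Ganem oxidation, in which the N-oxide oxygen displaces the allylic chloride and elimination of N-methylmorpholine delivers the 2-substituted acrolein under near-neutral conditions that should leave the vinyl oxirane intact.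

Step 9
Reactants: 14 2-[(1S,5S,6R)-2-methyl-7-oxabicyclo[4.1.0]hept-2-en-5-yl]prop-2-enal
Product: 16 (3S)-2-[(1S,5S,6R)-2-methyl-7-oxabicyclo[4.1.0]hept-2-en-5-yl]hexa-1,5-dien-3-ol, via borinate ester 15 (not isolated)
Conditions: (−)-Ipc2B(allyl), Et2O, −78 °C; then HOCH2CH2NH2, 23 °C
Reagents that add atoms: (−)-B-allyldiisopinocampheylborane, C=CCB([C@@H]1C[C@@H]2C[C@H]([C@H]1C)C2(C)C)[C@@H]1C[C@@H]2C[C@H]([C@H]1C)C2(C)C
Why: Brown asymmetric allylboration through a chair Zimmerman–Traxler transition state, in which the (−)-Ipc2B reagent (from (+)-α-pinene) delivers allyl to the Si face of the aldehyde under reagent control and sets C8 as S, with a non-oxidative ethanolamine work-up that spares the oxirane.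

Step 10
Reactants: 16 (3S)-2-[(1S,5S,6R)-2-methyl-7-oxabicyclo[4.1.0]hept-2-en-5-yl]hexa-1,5-dien-3-ol
Product: 17 (3S)-2-[(1S,5S,6R)-2-methyl-7-oxabicyclo[4.1.0]hept-2-en-5-yl]hexa-1,5-dien-3-yl acetate
Conditions: Ac2O, pyridine, DMAP (cat.), CH2Cl2, 0 °C
Reagents that add atoms: acetic anhydride, CC(=O)OC(C)=O
Why: DMAP-catalysed acetylation fixes the C8 acetate while this is the only hydroxyl in the molecule.

Step 11
Reactants: 17 (3S)-2-[(1S,5S,6R)-2-methyl-7-oxabicyclo[4.1.0]hept-2-en-5-yl]hexa-1,5-dien-3-yl acetate; 18 angelic acid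
Product: 19 (1R,5S,6R)-5-[(3S)-3-acetoxyhexa-1,5-dien-2-yl]-6-hydroxy-2-methylcyclohex-2-en-1-yl (2Z)-2-methylbut-2-enoate
Conditions: PhMe, 0 → 23 °C (18 in excess)
Reagents that add atoms: none
Why: Acid-promoted SN2-type opening of the vinyl oxirane by the carboxylic acid is expected at the allylic carbon C6 with inversion, giving the trans hydroxy ester with the angelate on C6 and a free C5–OH cis to the C4 chain, and the absence of base or acyl-transfer catalyst keeps the Z geometry of the angelate.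

Step 12
Reactants: 19 (1R,5S,6R)-5-[(3S)-3-acetoxyhexa-1,5-dien-2-yl]-6-hydroxy-2-methylcyclohex-2-en-1-yl (2Z)-2-methylbut-2-enoate
Product: 20 (1S,2S,3R,4S,6S)-4-[(3S)-3-acetoxyhexa-1,5-dien-2-yl]-3-hydroxy-1-methyl-7-oxabicyclo[4.1.0]heptan-2-yl (2Z)-2-methylbut-2-enoate
Conditions: VO(acac)2 (cat.), t-BuOOH, CH2Cl2, 0 → 23 °C
Reagents that add atoms: tert-butyl hydroperoxide, CC(C)(C)OO
Why: Hydroxyl-directed epoxidation of the cyclic homoallylic alcohol, in which the axial C5–OH delivers oxygen to the C1=C2 face cis to itself and anti to the pseudo-axial C6 ester (setting C1 and C2), while the side-chain 1,1-disubstituted alkene is deactivated by its allylic acetate and the terminal alkene and the angelate are inert.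

Step 13
Reactants: 20 (1S,2S,3R,4S,6S)-4-[(3S)-3-acetoxyhexa-1,5-dien-2-yl]-3-hydroxy-1-methyl-7-oxabicyclo[4.1.0]heptan-2-yl (2Z)-2-methylbut-2-enoate; 18 angelic acid
Product: 22 (1S,2S,3R,4S,6S)-4-[(3S)-3-acetoxyhexa-1,5-dien-2-yl]-1-methyl-7-oxabicyclo[4.1.0]heptane-2,3-diyl bis[(2Z)-2-methylbut-2-enoate], via mixed anhydride 21 (not isolated)
Conditions: 18, 2,4,6-Cl3C6H2COCl, Et3N, PhMe, 23 °C; then 20, 80 °C
Reagents that add atoms: none
Why: Yamaguchi-type acylation by the angelic 2,4,6-trichlorobenzoic mixed anhydride, run without DMAP, should acylate the hindered C5–OH at the less hindered angeloyl carbonyl without Z to E isomerisation.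

Step 14
Reactants: 22 (1S,2S,3R,4S,6S)-4-[(3S)-3-acetoxyhexa-1,5-dien-2-yl]-1-methyl-7-oxabicyclo[4.1.0]heptane-2,3-diyl bis[(2Z)-2-methylbut-2-enoate]
Product: 23 CNP0188566.1, (1S,2S,3R,4S,6S)-4-[(3S)-3-acetoxy-6-methylhepta-1,5-dien-2-yl]-1-methyl-7-oxabicyclo[4.1.0]heptane-2,3-diyl bis[(2Z)-2-methylbut-2-enoate]
Conditions: 2-methyl-2-butene (excess), second-generation Grubbs catalyst (H2IMes)(PCy3)Cl2Ru=CHPh (cat.), CH2Cl2, 40 °C
Reagents that add atoms: 2-methyl-2-butene, CC=C(C)C
Why: Olefin cross-metathesis of the only monosubstituted alkene with 2-methyl-2-butene turns the allyl group into the prenyl group, while the 1,1-disubstituted alkene, the angelates and the oxirane should not engage the ruthenium carbene.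

**Compound list**

1 | (R)-(−)-carvone | CC1=CC[C@H](CC1=O)C(C)=C | starting material
2 | (5R)-5-(3-chloroprop-1-en-2-yl)-2-methylcyclohex-2-en-1-one | CC1=CC[C@H](CC1=O)C(=C)CCl | intermediate
3 | potassium (3R)-3-(3-chloroprop-1-en-2-yl)-6-methylcyclohexa-1,5-dien-1-olate (not isolated) | CC1=CC[C@H](C=C1[O-])C(=C)CCl.[K+] | intermediate
4 | (5S,6S)-5-(3-chloroprop-1-en-2-yl)-6-hydroxy-2-methylcyclohex-2-en-1-one | CC1=CC[C@H]([C@H](O)C1=O)C(=C)CCl | intermediate
5 | methyl (2Z,5S)-6-(chloromethyl)-5-formyl-2-methylhepta-2,6-dienoate (not isolated) | COC(=O)/C(C)=C\C[C@H](C=O)C(=C)CCl | intermediate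
6 | methyl (2Z,5S)-6-(chloromethyl)-5-(hydroxymethyl)-2-methylhepta-2,6-dienoate | COC(=O)/C(C)=C\C[C@H](CO)C(=C)CCl | intermediate
7 | (2Z,5S)-6-(chloromethyl)-5-(hydroxymethyl)-2-methylhepta-2,6-dien-1-ol | OC/C(C)=C\C[C@H](CO)C(=C)CCl | intermediate
8 | (2Z,5S)-6-(chloromethyl)-5-(hydroxymethyl)-2-methylhepta-2,6-dienal | O=C/C(C)=C\C[C@H](CO)C(=C)CCl | intermediate
9 | (2S,4Z)-2-(3-chloroprop-1-en-2-yl)-5-methyl-6-oxohex-4-en-1-yl trifluoromethanesulfonate (not isolated) | O=C/C(C)=C\C[C@H](COS(=O)(=O)C(F)(F)F)C(=C)CCl | intermediate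
10 | [(2S,4Z)-2-(3-chloroprop-1-en-2-yl)-5-methyl-6-oxohex-4-en-1-yl]diphenylsulfonium trifluoromethanesulfonate | O=C/C(C)=C\C[C@H](C[S+](c1ccccc1)c1ccccc1)C(=C)CCl.[O-]S(=O)(=O)C(F)(F)F | intermediate
11 | diphenylsulfonium ylide of 10, carbanion at C5 (not isolated) | O=C/C(C)=C\C[C@H]([CH-][S+](c1ccccc1)c1ccccc1)C(=C)CCl | intermediate
12 | diphenyl[(1S,2S,6S)-6-(3-chloroprop-1-en-2-yl)-3-methyl-2-oxidocyclohex-3-en-1-yl]sulfonium, betaine (not isolated) | CC1=CC[C@H]([C@H]([S+](c2ccccc2)c2ccccc2)[C@H]1[O-])C(=C)CCl | intermediate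
13 | (1S,5S,6R)-5-(3-chloroprop-1-en-2-yl)-2-methyl-7-oxabicyclo[4.1.0]hept-2-ene | CC1=CC[C@H]([C@H]2O[C@@H]12)C(=C)CCl | intermediate
14 | 2-[(1S,5S,6R)-2-methyl-7-oxabicyclo[4.1.0]hept-2-en-5-yl]prop-2-enal | CC1=CC[C@H]([C@H]2O[C@@H]12)C(=C)C=O | intermediate
15 | (3S)-2-[(1S,5S,6R)-2-methyl-7-oxabicyclo[4.1.0]hept-2-en-5-yl]hexa-1,5-dien-3-yl diisopinocampheylborinate (not isolated) | CC1=CC[C@H]([C@H]2O[C@@H]12)C(=C)[C@H](CC=C)OB([C@@H]1C[C@@H]2C[C@H]([C@H]1C)C2(C)C)[C@@H]1C[C@@H]2C[C@H]([C@H]1C)C2(C)C | intermediate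
16 | (3S)-2-[(1S,5S,6R)-2-methyl-7-oxabicyclo[4.1.0]hept-2-en-5-yl]hexa-1,5-dien-3-ol | CC1=CC[C@H]([C@H]2O[C@@H]12)C(=C)[C@@H](O)CC=C | intermediate
17 | (3S)-2-[(1S,5S,6R)-2-methyl-7-oxabicyclo[4.1.0]hept-2-en-5-yl]hexa-1,5-dien-3-yl acetate | CC1=CC[C@H]([C@H]2O[C@@H]12)C(=C)[C@@H](OC(C)=O)CC=C | intermediate
18 | angelic acid, (2Z)-2-methylbut-2-enoic acid | C/C=C(/C)C(=O)O | starting material
19 | (1R,5S,6R)-5-[(3S)-3-acetoxyhexa-1,5-dien-2-yl]-6-hydroxy-2-methylcyclohex-2-en-1-yl (2Z)-2-methylbut-2-enoate | CC1=CC[C@H]([C@@H](O)[C@@H]1OC(=O)/C(C)=C\C)C(=C)[C@@H](OC(C)=O)CC=C | intermediate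
20 | (1S,2S,3R,4S,6S)-4-[(3S)-3-acetoxyhexa-1,5-dien-2-yl]-3-hydroxy-1-methyl-7-oxabicyclo[4.1.0]heptan-2-yl (2Z)-2-methylbut-2-enoate | C[C@]12O[C@H]1C[C@H]([C@@H](O)[C@@H]2OC(=O)/C(C)=C\C)C(=C)[C@@H](OC(C)=O)CC=C | intermediate
21 | (2Z)-2-methylbut-2-enoic 2,4,6-trichlorobenzoic anhydride (not isolated) | C/C=C(/C)C(=O)OC(=O)c1c(Cl)cc(Cl)cc1Cl | intermediate
22 | (1S,2S,3R,4S,6S)-4-[(3S)-3-acetoxyhexa-1,5-dien-2-yl]-1-methyl-7-oxabicyclo[4.1.0]heptane-2,3-diyl bis[(2Z)-2-methylbut-2-enoate] | C[C@]12O[C@H]1C[C@H]([C@@H](OC(=O)/C(C)=C\C)[C@@H]2OC(=O)/C(C)=C\C)C(=C)[C@@H](OC(C)=O)CC=C | intermediate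
23 | CNP0188566.1, (1S,2S,3R,4S,6S)-4-[(3S)-3-acetoxy-6-methylhepta-1,5-dien-2-yl]-1-methyl-7-oxabicyclo[4.1.0]heptane-2,3-diyl bis[(2Z)-2-methylbut-2-enoate] | C=C([C@H](CC=C(C)C)OC(C)=O)[C@@H]1C[C@@H]2O[C@]2(C)[C@@H](OC(=O)/C(C)=C\C)[C@@H]1OC(=O)/C(C)=C\C | target

**Count**

Total steps: 14. Longest linear sequence: 14 steps, from (R)-carvone 1 to 23; angelic acid 18 is used as purchased.

**Steps most likely to fail**

Step 7. The base may trigger E2 loss of Ph2S through the allylic C4–H, or γ-deprotonation of the enal, instead of ylide formation. The ylide may also add through the cis betaine, which cannot close and would collapse by hydride shift, and facial control by C4 may be incomplete. The fallback closes the same bond reductively; it sets out from 7 and comes back at 13. Diol 7 would be oxidised at both carbinols (Dess–Martin periodinane, NaHCO3) to the dialdehyde (2Z,5S)-5-(3-chloroprop-1-en-2-yl)-2-methylhex-2-enedial F1, used at once. F1 would be cyclised with Cp2TiPh (from Cp2TiCl2, i-PrMgCl and PhMgBr; trivalent titanium) in THF at −78 °C, a pinacol coupling that is trans-selective for 1,6-dials and should reduce the aldehydes faster than the allylic chloride. The product should be the trans diol (1R,2R,6S)-6-(3-chloroprop-1-en-2-yl)-3-methylcyclohex-3-ene-1,2-diol F2; the isomer with C5–OH cis to the C4 chain is the one needed and is expected if the two bulky titanoxy groups stay anti while the C4 chain is equatorial. Mitsunobu cyclodehydration (PPh3, diisopropyl azodicarboxylate) should then activate the allylic C6–OH, which the C5 oxygen displaces with inversion, giving 13.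

Step 6. Alkylation of the weakly nucleophilic Ph2S may be slow, so that the β-branched triflate ionises or eliminates first and the Z enal isomerises to E. The fallback makes the salt before the aldehyde exists; it sets out from 6 and comes back at 10. Hydroxy ester 6 would be triflated (Tf2O, 2,6-di-tert-butyl-4-methylpyridine) and warmed in neat Ph2S to the sulfonium ester [(2S,4Z)-2-(3-chloroprop-1-en-2-yl)-6-methoxy-5-methyl-6-oxohex-4-en-1-yl]diphenylsulfonium trifluoromethanesulfonate F3, whose Z enoate is configurationally robust. Reduction with i-Bu2AlH at −78 °C should give the allylic alcohol [(2S,4Z)-2-(3-chloroprop-1-en-2-yl)-6-hydroxy-5-methylhex-4-en-1-yl]diphenylsulfonium trifluoromethanesulfonate F4, and Dess–Martin oxidation then gives 10.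

Step 13. Acylation of the hindered C5–OH may be sluggish, so that Z to E isomerisation of the activated angeloyl unit and opening of the neighbouring oxirane compete. The fallback builds the angelate double bond on the molecule; it sets out from 20 and comes back at 22. Alcohol 20 would be acylated with 2-[bis(2,2,2-trifluoroethoxy)phosphoryl]propanoic acid (N,N′-diisopropylcarbodiimide, DMAP, CH2Cl2) to the phosphonate ester (1S,2S,3R,4S,6S)-4-[(3S)-3-acetoxyhexa-1,5-dien-2-yl]-3-{2-[bis(2,2,2-trifluoroethoxy)phosphoryl]propanoyloxy}-1-methyl-7-oxabicyclo[4.1.0]heptan-2-yl (2Z)-2-methylbut-2-enoate F5 (both epimers at the phosphonate carbon). Still–Gennari olefination with acetaldehyde (KN(SiMe3)2, 18-crown-6, THF, −78 °C) should then give the Z trisubstituted enoate, that is 22.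

**Further compounds**

F1 | step 7 | (2Z,5S)-5-(3-chloroprop-1-en-2-yl)-2-methylhex-2-enedial | O=C/C(C)=C\C[C@H](C=O)C(=C)CCl
F2 | step 7 | (1R,2R,6S)-6-(3-chloroprop-1-en-2-yl)-3-methylcyclohex-3-ene-1,2-diol | CC1=CC[C@H]([C@@H](O)[C@@H]1O)C(=C)CCl
F3 | step 6 | [(2S,4Z)-2-(3-chloroprop-1-en-2-yl)-6-methoxy-5-methyl-6-oxohex-4-en-1-yl]diphenylsulfonium trifluoromethanesulfonate | COC(=O)/C(C)=C\C[C@H](C[S+](c1ccccc1)c1ccccc1)C(=C)CCl.[O-]S(=O)(=O)C(F)(F)F
F4 | step 6 | [(2S,4Z)-2-(3-chloroprop-1-en-2-yl)-6-hydroxy-5-methylhex-4-en-1-yl]diphenylsulfonium trifluoromethanesulfonate | OC/C(C)=C\C[C@H](C[S+](c1ccccc1)c1ccccc1)C(=C)CCl.[O-]S(=O)(=O)C(F)(F)F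
F5 | step 13 | (1S,2S,3R,4S,6S)-4-[(3S)-3-acetoxyhexa-1,5-dien-2-yl]-3-{2-[bis(2,2,2-trifluoroethoxy)phosphoryl]propanoyloxy}-1-methyl-7-oxabicyclo[4.1.0]heptan-2-yl (2Z)-2-methylbut-2-enoate | C[C@]12O[C@H]1C[C@H]([C@@H](OC(=O)C(C)P(=O)(OCC(F)(F)F)OCC(F)(F)F)[C@@H]2OC(=O)/C(C)=C\C)C(=C)[C@@H](OC(C)=O)CC=C
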